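The 1,2-dihydronaphthalene ring is assembled by forming C4–C4a and C1–C2 in one pot. The key step exploits the 4-hydroxy-3,5-dimethoxyphenyl ring on C1: carried as its p-quinone methide it makes C1 electrophilic, while C4a, the arene carbon ortho to the C1 attachment, bears bromine. The C4=C3(C10)–C2(C9) chain is an itaconate diester. A Heck reaction joins the itaconate CH2= carbon (C4) to C4a; the arylidene succinate so formed is acidic at C2 through conjugation into the quinone methide and closes onto C1 by intramolecular 1,6-addition. (−)-Menthyl esters make the trans products separable diastereomers; both ester carbons are then reduced and C10 is reoxidised.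

Key step: step 5

Remark (assumption): locants are those of the dihydronaphthalene with the aryl-bearing sp3 carbon as C1, C2 carrying the CH2OH carbon C9 and C3 the formyl carbon C10. Step 5 is assumed to give both trans diastereomers of 11 in comparable amounts, separable by crystallisation or chromatography, and only the (1S,2R) isomer is carried forward.

Step 1
Reactants: 1 4-bromo-2,6-dimethoxyphenol
Product: 2 5-bromo-1,3-dimethoxy-2-(methoxymethoxy)benzene
Conditions: NaH, MOMCl, DMF, 0 °C to rt
Reagents that add atoms: chloromethyl methyl ether (MOMCl), COCCl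
Why: Williamson-type O-alkylation of the phenoxide (MOM protection) should mask the future C7 hydroxyl through the organolithium, Pd, hydride and oxidation steps and leave it removable by mild acid at the end.

Step 2
Reactants: 2 5-bromo-1,3-dimethoxy-2-(methoxymethoxy)benzene
Product: 3 6-bromo-2,4-dimethoxy-3-(methoxymethoxy)benzaldehyde
Conditions: LDA, THF, −78 °C; DMF; H2O
Reagents that add atoms: N,N-dimethylformamide (DMF), CN(C)C=O
Why: Directed ortho-lithiation and formylation should give a single aldehyde, because the two equivalent ring C–H positions are the only ones present, lie between Br and OMe, and are deprotonated by the non-nucleophilic amide without Br/Li exchange.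

Step 3
Reactants: 3 6-bromo-2,4-dimethoxy-3-(methoxymethoxy)benzaldehyde; 4 2,6-dimethoxyphenol
Product: 6 4-{[6-bromo-2,4-dimethoxy-3-(methoxymethoxy)phenyl]methylidene}-2,6-dimethoxycyclohexa-2,5-dien-1-one, via Mannich base 5 (not isolated)
Conditions: piperidine (2 equiv), toluene, reflux (Dean–Stark); then Ac2O, 90 °C
Reagents that add atoms: none
Why: Betti-type Mannich condensation at the free para position of the phenol followed by acetic anhydride-triggered 1,6-elimination of piperidine is the standard preparation of δ-aryl p-quinone methides, and the symmetric dienone ring leaves no E/Z issue.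

Step 4
Reactants: 7 itaconic acid; 8 (−)-menthol
Product: 9 di-(−)-menthyl itaconate
Conditions: 8 (2.2 equiv in total), p-TsOH·H2O (cat.), hydroquinone (trace), toluene, reflux (Dean–Stark)
Reagents that add atoms: (−)-menthol (the second equivalent of 8), CC(C)[C@@H]1CC[C@@H](C)C[C@H]1O
Why: Acid-catalysed azeotropic Fischer esterification should consume two equivalents of menthol, one per carboxyl group, by the acyl–oxygen pathway that leaves the menthol stereocentres untouched, and it avoids the amine bases that isomerise itaconates to citraconates or mesaconates.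

Step 5
Reactants: 6 4-{[6-bromo-2,4-dimethoxy-3-(methoxymethoxy)phenyl]methylidene}-2,6-dimethoxycyclohexa-2,5-dien-1-one; 9 di-(−)-menthyl itaconate (2 equiv)
Product: 11 di-(−)-menthyl (1S,2R)-1-(4-hydroxy-3,5-dimethoxyphenyl)-6,8-dimethoxy-7-(methoxymethoxy)-1,2-dihydronaphthalene-2,3-dicarboxylate, via arylidene succinate 10 (not isolated)
Conditions: Pd(OAc)2 (5 mol %), P(o-tol)3 (12 mol %), KOAc, DMF, 100 °C; then DBU (0.3 equiv), 40 °C; separation of the two trans diastereomers
Reagents that add atoms: none
Why: Pd(0) inserts into the C4a–Br bond, the aryl group adds to the CH2 terminus of the itaconate (the preferred carbon of a 1,1-disubstituted acrylate) and β-hydride elimination gives the arylidene succinate 10, which forms the C4–C4a bond; acetate then removes a C2–H, which is α to an ester and conjugated through the styrene and the arene into the quinone methide, and the delocalised anion attacks the methide carbon to form C1–C2 and restore the phenol ring. The closest known reaction types are the Heck arylation of itaconates, domino Heck–Michael sequences and base-mediated 1,6-additions of ester enolates to p-quinone methides. The single ring that is closed forms by a 6-exo-trig intramolecular 1,6-conjugate addition, equivalent to a 6π-electrocyclisation of the o-quinodimethane form of the anion. C1 is fixed irreversibly in this closure, whereas C2 remains α to an ester and is equilibrated by DBU to the trans-1,2 arrangement, in which the C1 aryl group and the C2 ester are pseudoaxial and avoid the C8 methoxy group and the C3 ester. The absolute configuration is not dictated by any reagent, so both trans diastereomers are expected and the (−)-menthyl esters act as covalent resolving groups that allow the (1S,2R) isomer to be isolated. The step needs the Heck event to precede any intermolecular attack on the quinone methide, which should be secured because acetate is too weak to deprotonate 9 but deprotonates 10, whose anion is stabilised by the quinone methide, and because both β-hydride regioisomers and both alkene geometries of 10 converge on the same anion.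

Step 6
Reactants: 11 di-(−)-menthyl (1S,2R)-1-(4-hydroxy-3,5-dimethoxyphenyl)-6,8-dimethoxy-7-(methoxymethoxy)-1,2-dihydronaphthalene-2,3-dicarboxylate
Product: 12 [(1S,2R)-1-(4-hydroxy-3,5-dimethoxyphenyl)-6,8-dimethoxy-7-(methoxymethoxy)-1,2-dihydronaphthalene-2,3-diyl]dimethanol
Conditions: DIBAL-H (7 equiv), CH2Cl2, −78 to 0 °C; aq. potassium sodium tartrate
Reagents that add atoms: none
Why: DIBAL-H ester reduction should take both esters to primary alcohols with clean 1,2-selectivity on the conjugated one, releasing the menthol auxiliaries and leaving C1 and C2 untouched.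

Step 7
Reactants: 12 [(1S,2R)-1-(4-hydroxy-3,5-dimethoxyphenyl)-6,8-dimethoxy-7-(methoxymethoxy)-1,2-dihydronaphthalene-2,3-diyl]dimethanol
Product: 13 (1S,2R)-2-(hydroxymethyl)-1-(4-hydroxy-3,5-dimethoxyphenyl)-6,8-dimethoxy-7-(methoxymethoxy)-1,2-dihydronaphthalene-3-carbaldehyde
Conditions: activated MnO2, CH2Cl2, rt
Reagents that add atoms: none
Why: Chemoselective MnO2 oxidation should convert only the allylic (cinnamyl-type) C10 alcohol into the push–pull enal and leave the saturated C9 alcohol and both stereocentres unchanged.

Step 8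
Reactants: 13 (1S,2R)-2-(hydroxymethyl)-1-(4-hydroxy-3,5-dimethoxyphenyl)-6,8-dimethoxy-7-(methoxymethoxy)-1,2-dihydronaphthalene-3-carbaldehyde
Product: 14 (1S,2R)-7-hydroxy-2-(hydroxymethyl)-1-(4-hydroxy-3,5-dimethoxyphenyl)-6,8-dimethoxy-1,2-dihydronaphthalene-3-carbaldehyde (CNP0313592.1)
Conditions: 2 M aq. HCl, THF, 40 °C
Reagents that add atoms: none
Why: Acid-catalysed acetal hydrolysis should remove the MOM group from the electron-rich phenol under conditions that the enal, the primary alcohol and the non-epimerisable C1 and thermodynamically trans C2 centres tolerate.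

Compound list
1 | 4-bromo-2,6-dimethoxyphenol | COc1cc(Br)cc(OC)c1O | starting material
2 | 5-bromo-1,3-dimethoxy-2-(methoxymethoxy)benzene | COCOc1c(OC)cc(Br)cc1OC | intermediate
3 | 6-bromo-2,4-dimethoxy-3-(methoxymethoxy)benzaldehyde | COCOc1c(OC)cc(Br)c(C=O)c1OC | intermediate
4 | 2,6-dimethoxyphenol | COc1cccc(OC)c1O | starting material
5 | 4-{[6-bromo-2,4-dimethoxy-3-(methoxymethoxy)phenyl](piperidin-1-yl)methyl}-2,6-dimethoxyphenol (racemic Mannich base) | COCOc1c(OC)cc(Br)c(C(N2CCCCC2)c2cc(OC)c(O)c(OC)c2)c1OC | intermediate
6 | 4-{[6-bromo-2,4-dimethoxy-3-(methoxymethoxy)phenyl]methylidene}-2,6-dimethoxycyclohexa-2,5-dien-1-one | COCOc1c(OC)cc(Br)c(C=C2C=C(OC)C(=O)C(OC)=C2)c1OC | intermediate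
7 | itaconic acid (2-methylidenebutanedioic acid) | C=C(CC(=O)O)C(=O)O | starting material
8 | (−)-menthol, (1R,2S,5R)-2-isopropyl-5-methylcyclohexan-1-ol | CC(C)[C@@H]1CC[C@@H](C)C[C@H]1O | starting material
9 | di-(−)-menthyl itaconate, bis[(1R,2S,5R)-2-isopropyl-5-methylcyclohexyl] 2-methylidenebutanedioate | C=C(CC(=O)O[C@@H]1C[C@H](C)CC[C@H]1C(C)C)C(=O)O[C@@H]1C[C@H](C)CC[C@H]1C(C)C | intermediate
10 | di-(−)-menthyl (E)-2-({2-[(3,5-dimethoxy-4-oxocyclohexa-2,5-dien-1-ylidene)methyl]-3,5-dimethoxy-4-(methoxymethoxy)phenyl}methylidene)butanedioate | COCOc1c(OC)cc(/C=C(\CC(=O)O[C@@H]2C[C@H](C)CC[C@H]2C(C)C)C(=O)O[C@@H]2C[C@H](C)CC[C@H]2C(C)C)c(C=C2C=C(OC)C(=O)C(OC)=C2)c1OC | intermediate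
11 | di-(−)-menthyl (1S,2R)-1-(4-hydroxy-3,5-dimethoxyphenyl)-6,8-dimethoxy-7-(methoxymethoxy)-1,2-dihydronaphthalene-2,3-dicarboxylate | COc1cc([C@H]2c3c(cc(OC)c(OCOC)c3OC)C=C(C(=O)O[C@@H]4C[C@H](C)CC[C@H]4C(C)C)[C@@H]2C(=O)O[C@@H]4C[C@H](C)CC[C@H]4C(C)C)cc(OC)c1O | intermediate
12 | [(1S,2R)-1-(4-hydroxy-3,5-dimethoxyphenyl)-6,8-dimethoxy-7-(methoxymethoxy)-1,2-dihydronaphthalene-2,3-diyl]dimethanol | COc1cc([C@H]2c3c(cc(OC)c(OCOC)c3OC)C=C(CO)[C@@H]2CO)cc(OC)c1O | intermediate
13 | (1S,2R)-2-(hydroxymethyl)-1-(4-hydroxy-3,5-dimethoxyphenyl)-6,8-dimethoxy-7-(methoxymethoxy)-1,2-dihydronaphthalene-3-carbaldehyde | COc1cc([C@H]2c3c(cc(OC)c(OCOC)c3OC)C=C(C=O)[C@@H]2CO)cc(OC)c1O | intermediate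
14 | (1S,2R)-7-hydroxy-2-(hydroxymethyl)-1-(4-hydroxy-3,5-dimethoxyphenyl)-6,8-dimethoxy-1,2-dihydronaphthalene-3-carbaldehyde (CNP0313592.1) | COc1cc([C@H]2c3c(cc(OC)c(O)c3OC)C=C(C=O)[C@@H]2CO)cc(OC)c1O | target

Total step count: 8
Longest linear sequence: 7 steps (1, 2, 3, 5, 6, 7, 8); step 4 is a one-step side branch.

Steps most likely to fail

1. Step 5 (key step). The quinone methide may be lost before the Heck event, through oligomerisation under Pd and base at 100 °C, addition of acetate or adventitious water, or premature intermolecular addition of the itaconate. Oxidative addition at the hindered, electron-rich bromide may also be slow. The fallback sets out from aldehyde 3 and separates the two bond formations. Aldehyde 3 is coupled with 9 under the same Pd(OAc)2/P(o-tol)3/KOAc Heck conditions, in which the aldehyde is inert, to give the formyl arylidene succinate F1. F1 is then condensed with 4 and piperidine in refluxing toluene to the Mannich base F2. On continued heating F2 loses piperidine to the quinone methide 10, which cyclises in the basic amine medium. DBU equilibration and diastereomer separation as in step 5 return the route at 11.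

2. Step 3. The 2,6-dimethoxy quinone methide may not survive isolation (hydration, dimerisation), or O-acetylation of the phenol may compete with the elimination of piperidine. The fallback sets out from 3 and 4. The condensation is stopped at the Mannich base 5, which is isolated without Ac2O and used in place of 6 under the step 5 conditions. Thermal loss of piperidine at 100 °C then releases 6 only in low stationary concentration next to the Pd catalyst and 9, which is used in larger excess to allow for aza-Michael consumption by piperidine. The route is rejoined at 11, and no new compound arises (F0).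

3. Step 7. Oxidation of the free 4-hydroxy-3,5-dimethoxyphenyl ring (phenoxyl radical formation, quinone methide formation at the doubly benzylic C1–H, coupling) may compete with oxidation of the allylic alcohol. The fallback sets out from 11. The free phenol is masked as a second MOM ether (MOMCl, iPr2NEt, CH2Cl2) to give the bis-MOM diester F3. DIBAL-H reduction gives the bis-MOM diol F4, and MnO2 then oxidises only the allylic alcohol to the bis-MOM enal F5. Aqueous HCl in THF removes both MOM groups and rejoins the route at 14.

Further compounds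
F1 | step 5 | di-(−)-menthyl (E)-2-{[2-formyl-3,5-dimethoxy-4-(methoxymethoxy)phenyl]methylidene}butanedioate | COCOc1c(OC)cc(/C=C(\CC(=O)O[C@@H]2C[C@H](C)CC[C@H]2C(C)C)C(=O)O[C@@H]2C[C@H](C)CC[C@H]2C(C)C)c(C=O)c1OC
F2 | step 5 | di-(−)-menthyl (E)-2-({2-[(4-hydroxy-3,5-dimethoxyphenyl)(piperidin-1-yl)methyl]-3,5-dimethoxy-4-(methoxymethoxy)phenyl}methylidene)butanedioate | COCOc1c(OC)cc(/C=C(\CC(=O)O[C@@H]2C[C@H](C)CC[C@H]2C(C)C)C(=O)O[C@@H]2C[C@H](C)CC[C@H]2C(C)C)c(C(N3CCCCC3)c3cc(OC)c(O)c(OC)c3)c1OC
F0 | step 3 | none | none
F3 | step 7 | di-(−)-menthyl (1S,2R)-1-[3,5-dimethoxy-4-(methoxymethoxy)phenyl]-6,8-dimethoxy-7-(methoxymethoxy)-1,2-dihydronaphthalene-2,3-dicarboxylate | COCOc1c(OC)cc([C@H]2c3c(cc(OC)c(OCOC)c3OC)C=C(C(=O)O[C@@H]4C[C@H](C)CC[C@H]4C(C)C)[C@@H]2C(=O)O[C@@H]4C[C@H](C)CC[C@H]4C(C)C)cc1OC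
F4 | step 7 | {(1S,2R)-1-[3,5-dimethoxy-4-(methoxymethoxy)phenyl]-6,8-dimethoxy-7-(methoxymethoxy)-1,2-dihydronaphthalene-2,3-diyl}dimethanol | COCOc1c(OC)cc([C@H]2c3c(cc(OC)c(OCOC)c3OC)C=C(CO)[C@@H]2CO)cc1OC
F5 | step 7 | (1S,2R)-1-[3,5-dimethoxy-4-(methoxymethoxy)phenyl]-2-(hydroxymethyl)-6,8-dimethoxy-7-(methoxymethoxy)-1,2-dihydronaphthalene-3-carbaldehyde | COCOc1c(OC)cc([C@H]2c3c(cc(OC)c(OCOC)c3OC)C=C(C=O)[C@@H]2CO)cc1OC
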